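**Strategy**

Flavan locants are used, primed for the lower unit. The target is cut at the two bonds that stitch the dearomatised lower flavan to the upper flavan-4-ol: the C-8'–C-8a' bond of the cyclohexadienone ring and the aryl ether bond from the ketal oxygen on C-8a' to C-5. The key step exploits C-8a' being a ketal carbon next to quaternary C-8' inside a six-membered carbocycle: a lactone trienolate closes that ring by 6π-electrocyclisation (vinylogous Dieckmann addition) and the resulting lactolate is arylated by the ortho C-5 iodide under CuI catalysis, forming the dihydrofuran ring and both quaternary stereocentres at once. The precursor is an (S)-6-phenyl-δ-lactone bearing a silyloxydienyl chain attached to an iodinated flavan.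

Key step: step 17

Remark (assumption): the (R)-enantiomer of t-BuPyOx is taken to deliver the (S)-flavanone in step 2, by analogy with the facial sense on cyclic enones; if the sense is the reverse, its antipode is used.
Remark (abbreviations): Ar = (2S,4R)-4-(tert-butyldimethylsilyloxy)-7,8-dimethoxy-2-phenylchroman-6-yl; ArI = the same group with iodine at C-5.
Remark (locants): in the lactone intermediates the lactone carbonyl carbon is the future C-8a' and its α-carbon the future C-4a'; the side-chain carbons are C-5' (silyloxy), C-6', C-7' (OMe) and C-8' (OMe, aryl).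

**Route**

Step 1
Reactants: 1 1-(2-hydroxy-3,4-dimethoxyphenyl)ethan-1-one
Product: 3 7,8-dimethoxy-4H-chromen-4-one, via enaminone 2 (not isolated)
Conditions: Me2NCH(OMe)2, 95 °C; then conc. HCl, CH2Cl2, 40 °C
Reagents that add atoms: N,N-dimethylformamide dimethyl acetal, COC(OC)N(C)C
Why: Enaminone condensation of the methyl ketone with the amide acetal, then acid-promoted addition–elimination of the phenol onto the enaminone (chromone synthesis); no stereocentre is formed.

Step 2
Reactants: 3 7,8-dimethoxy-4H-chromen-4-one; 4 phenylboronic acid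
Product: 5 (2S)-7,8-dimethoxy-2-phenylchroman-4-one
Conditions: Pd(OCOCF3)2 (5 mol%), (R)-t-BuPyOx (6 mol%), NH4PF6 (30 mol%), H2O (5 equiv), ClCH2CH2Cl, 60 °C
Reagents that add atoms: none
Why: Palladium-catalysed asymmetric conjugate addition of the arylboronic acid (arylpalladium 1,4-addition to the chromone enone), in which the pyridine-oxazoline ligand selects the enone face and should set C-2 as S.

Step 3
Reactants: 5 (2S)-7,8-dimethoxy-2-phenylchroman-4-one
Product: 6 (2S,4S)-7,8-dimethoxy-2-phenylchroman-4-ol (2,4-cis)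
Conditions: NaBH4, MeOH–THF, 0 °C
Reagents that add atoms: none
Why: Borohydride reduction of the ketone, in which axial hydride attack on the half-chair with equatorial 2-phenyl should give the equatorial, 2,4-cis (4S) alcohol.

Step 4
Reactants: 6 (2S,4S)-7,8-dimethoxy-2-phenylchroman-4-ol
Product: 7 (2S,4R)-7,8-dimethoxy-2-phenylchroman-4-yl 4-nitrobenzoate (2,4-trans)
Conditions: 4-O2NC6H4CO2H, PPh3, DIAD, THF, 0 °C → rt
Reagents that add atoms: 4-nitrobenzoic acid, O=C(O)c1ccc(cc1)[N+](=O)[O-]
Why: Mitsunobu esterification, whose SN2 displacement of the oxyphosphonium by the carboxylate inverts C-4 to R and so gives the 2,4-trans ester.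

Step 5
Reactants: 7 (2S,4R)-7,8-dimethoxy-2-phenylchroman-4-yl 4-nitrobenzoate
Product: 8 (2S,4R)-7,8-dimethoxy-2-phenylchroman-4-ol (2,4-trans)
Conditions: K2CO3 (cat.), MeOH, rt
Reagents that add atoms: none
Why: Base-catalysed transesterification (methanolysis) cleaves only the acyl–oxygen bond, so C-4 keeps its R configuration.

Step 6
Reactants: 8 (2S,4R)-7,8-dimethoxy-2-phenylchroman-4-ol
Product: 9 tert-butyl{[(2S,4R)-7,8-dimethoxy-2-phenylchroman-4-yl]oxy}dimethylsilane
Conditions: TBSCl, imidazole, DMF, rt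
Reagents that add atoms: tert-butyldimethylsilyl chloride, CC(C)(C)[Si](C)(C)Cl
Why: Imidazole-promoted silyl ether formation masks the benzylic alcohol for the strongly basic steps that follow.

Step 7
Reactants: 9 tert-butyl{[(2S,4R)-7,8-dimethoxy-2-phenylchroman-4-yl]oxy}dimethylsilane
Product: 10 {[(2S,4R)-6-bromo-7,8-dimethoxy-2-phenylchroman-4-yl]oxy}(tert-butyl)dimethylsilane
Conditions: NBS, MeCN, 0 °C
Reagents that add atoms: N-bromosuccinimide, O=C1CCC(=O)N1Br
Why: Electrophilic aromatic bromination, directed to C-6 because it is ortho to the 7-methoxy group and para to the ring oxygen, whereas C-5 is activated only by the twisted 8-methoxy group.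

Step 8
Reactants: 10 the 6-bromide; 11 3-(trimethylsilyl)prop-2-ynal
Product: 13 1-Ar-3-(trimethylsilyl)prop-2-yn-1-ol (both carbinol epimers), via aryllithium 12 (not isolated)
Conditions: n-BuLi, THF, −78 °C; then 11, −78 °C; aq. NH4Cl
Reagents that add atoms: none
Why: Bromine–lithium exchange followed by 1,2-addition of the aryllithium to the ynal; the carbinol centre (future C-8') forms as a mixture, which is immaterial because this carbon is planarised in step 17.

Step 9
Reactants: 13 1-Ar-3-(trimethylsilyl)prop-2-yn-1-ol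
Product: 15 3-Ar-3-methoxyprop-1-yne (epimers at the methoxy carbon), via silylalkyne ether 14 (not isolated)
Conditions: NaH, MeI, THF, 0 °C → rt; then K2CO3, MeOH, rt
Reagents that add atoms: iodomethane, CI
Why: Williamson etherification of the alkoxide with iodomethane, followed by base-mediated methanolysis of the alkynyl–silicon bond (protodesilylation).

Step 10
Reactants: 15 3-Ar-3-methoxyprop-1-yne
Product: 16 3-ArI-3-methoxyprop-1-yne
Conditions: NIS, CF3CO2H (5 mol%), MeCN, 0 °C, dark
Reagents that add atoms: N-iodosuccinimide, O=C1CCC(=O)N1I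
Why: Electrophilic aromatic iodination at the only remaining aromatic C–H of the chroman ring (C-5, para to the 8-methoxy group), the phenyl rings and the alkyne being far less nucleophilic.

Step 11
Reactants: 16 3-ArI-3-methoxyprop-1-yne
Product: 18 4-ArI-4-methoxybut-2-ynal, via lithium acetylide 17 (not isolated)
Conditions: LiN(i-Pr)2, THF, −78 °C; DMF; inverse quench into aq. KH2PO4
Reagents that add atoms: N,N-dimethylformamide, CN(C)C=O
Why: Formylation of the lithium acetylide with DMF (Bouveault-type acylation), the buffered inverse quench preventing addition of liberated dimethylamine to the ynal.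

Step 12
Reactants: 18 4-ArI-4-methoxybut-2-ynal
Product: 19 4-ArI-3,4-dimethoxybut-2-enal (E/Z mixture)
Conditions: MeOH, DABCO (10 mol%), CH2Cl2, 0 °C → rt
Reagents that add atoms: methanol, CO
Why: Amine-catalysed oxa-Michael (conjugate) addition of methanol to the ynal, which places the methoxy group regiospecifically on the β-carbon (future C-7').

Step 13
Reactants: 20 methyl 5-oxo-5-phenylpentanoate
Product: 22 (6S)-6-phenyltetrahydro-2H-pyran-2-one, via hydroxy ester 21 (not isolated)
Conditions: RuCl[(S,S)-TsDPEN](p-cymene) (1 mol%), HCO2H–Et3N (5:2), 40 °C; then TsOH·H2O (cat.), toluene, 60 °C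
Reagents that add atoms: none
Why: Noyori asymmetric transfer hydrogenation should set the benzylic carbinol as S by catalyst control (same sense as for acetophenone), and acid-catalysed lactonisation closes the δ-lactone without touching it.

Step 14
Reactants: 22 (6S)-6-phenyltetrahydro-2H-pyran-2-one; 19 4-ArI-3,4-dimethoxybut-2-enal
Product: 24 (6S)-3-(4-ArI-1-hydroxy-3,4-dimethoxybut-2-en-1-yl)-6-phenyltetrahydro-2H-pyran-2-one (diastereomer mixture), via lithium enolate 23 (not isolated)
Conditions: LiN(i-Pr)2, THF, −78 °C; then 19, −78 °C; aq. NH4Cl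
Reagents that add atoms: none
Why: Directed aldol addition of the lithium lactone enolate to the aldehyde (1,2-addition); the two new centres form as mixtures and are removed in steps 15 and 16.

Step 15
Reactants: 24 the aldol adduct
Product: 25 (6S)-3-(4-ArI-3,4-dimethoxybut-2-enoyl)-6-phenyltetrahydro-2H-pyran-2-one (keto/enol mixture)
Conditions: Dess–Martin periodinane, NaHCO3, CH2Cl2, 0 °C → rt
Reagents that add atoms: none
Why: Dess–Martin oxidation of the allylic alcohol to the β-keto lactone under buffered, non-acidic conditions that should spare the silyl and benzylic ethers.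

Step 16
Reactants: 25 the β-keto lactone
Product: 26 (6S)-3-[4-ArI-3,4-dimethoxy-1-(triisopropylsilyloxy)but-2-en-1-ylidene]-6-phenyltetrahydro-2H-pyran-2-one (alkene geometries and C-8' unassigned)
Conditions: i-Pr3SiOTf, Et3N, CH2Cl2, −78 → 0 °C
Reagents that add atoms: triisopropylsilyl trifluoromethanesulfonate, CC(C)[Si](C(C)C)(C(C)C)OS(=O)(=O)C(F)(F)F
Why: O-Silylation of the enolised β-keto lactone at the ketone oxygen (silyl enol ether formation, as for β-keto esters), which removes the acidic C-4a'–H and completes the triene array.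

Step 17
Reactants: 26 the silyloxydienyl lactone
Product: 29 pentacyclic ketal (2S,4R,2'S,8'S,8a'S) carrying the C-5' triisopropylsilyl dienol ether (C-4' as CH2) and the 4-O-TBS group, via potassium trienolate 27 (not isolated), via potassium lactolate 28 (not isolated)
Conditions: KN(SiMe3)2, THF, −78 → 0 °C; then CuI (20 mol%), 3,4,7,8-tetramethyl-1,10-phenanthroline (40 mol%), toluene, 80 °C
Reagents that add atoms: none
Why: Proposed new method: KN(SiMe3)2 removes the only acidic proton (C-8'–H, benzylic and vinylogous to the lactone carbonyl) to give trienolate 27, whose C-8'=C-7'–C-6'=C-5'–C-4a'=C-8a' array closes by thermal disrotatory 6π-electrocyclisation (equally a 6-exo-trig vinylogous Dieckmann addition) to lactolate 28, and the monovalent copper alkoxide is then arylated by the neighbouring C-5 iodide (oxidative addition, C–O reductive elimination), which makes the sequence irreversible. The closest known reaction types are the addition of ester enolates to δ-lactones that stops at the lactolate, the CuI/phenanthroline intramolecular O-arylation of tertiary alkoxides, and benzylic-anion addition/SNAr cascades to indoles and benzofurans; their merger on a lactone trienolate is new. The carbocycle closes in the 6π (6-exo-trig) mode and the dihydrofuran ring by intramolecular Ullmann-type etherification as a 5-membered closure onto the aryl iodide. C-8a' should be controlled by C-2': the new C–C bond must lie near the plane of the C-5'=C-4a' enol ether, hence pseudo-equatorial on the pyran chair, leaving the oxygen axial (anomeric) and trans to the equatorial phenyl; C-8' follows because only the epimer with the aryl group syn to the alkoxide can close the 5-membered ring, the other reverting by retro-addition. The step needs O-arylation of 28 to outrun lactolate collapse and vinylogous substitution at C-5', which the bulky i-Pr3Si group (slow silyl transfer, shielded C-5') and the pre-organised ortho iodide are meant to secure.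

Step 18
Reactants: 29 the pentacyclic silyl dienol ether
Product: 30 4-O-tert-butyldimethylsilyl-6''-demethoxyneocalycopterone
Conditions: Pd(OAc)2 (1.2 equiv), MeCN, 40 °C
Reagents that add atoms: none
Why: Saegusa–Ito oxidation: palladation of the silyl dienol ether at C-4a' and β-hydride elimination towards C-4', the only position with β-hydrogens, should unveil the C-5' ketone and the C-4a'=C-4' alkene without touching a stereocentre.

Step 19
Reactants: 30 4-O-tert-butyldimethylsilyl-6''-demethoxyneocalycopterone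
Product: 31 6''-demethoxyneocalycopterone
Conditions: HF·pyridine, pyridine, THF, 0 °C → rt
Reagents that add atoms: none
Why: Fluoride-mediated cleavage of the silyl ether (desilylation) under buffered conditions that should leave the ketal and the vinylogous ester intact.

**Compound list**

1 | 1-(2-hydroxy-3,4-dimethoxyphenyl)ethan-1-one | CC(=O)c1ccc(OC)c(OC)c1O | starting material
2 | (E)-3-(dimethylamino)-1-(2-hydroxy-3,4-dimethoxyphenyl)prop-2-en-1-one | CN(C)/C=C/C(=O)c1ccc(OC)c(OC)c1O | intermediate
3 | 7,8-dimethoxy-4H-chromen-4-one | O=C1C=COc2c1ccc(OC)c2OC | intermediate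
4 | phenylboronic acid | OB(O)c1ccccc1 | starting material
5 | (2S)-7,8-dimethoxy-2-phenylchroman-4-one | O=C1C[C@@H](c2ccccc2)Oc2c1ccc(OC)c2OC | intermediate
6 | (2S,4S)-7,8-dimethoxy-2-phenylchroman-4-ol | O[C@H]1C[C@@H](c2ccccc2)Oc2c1ccc(OC)c2OC | intermediate
7 | (2S,4R)-7,8-dimethoxy-2-phenylchroman-4-yl 4-nitrobenzoate | O=C(O[C@@H]1C[C@@H](c2ccccc2)Oc2c1ccc(OC)c2OC)c1ccc(cc1)[N+](=O)[O-] | intermediate
8 | (2S,4R)-7,8-dimethoxy-2-phenylchroman-4-ol | O[C@@H]1C[C@@H](c2ccccc2)Oc2c1ccc(OC)c2OC | intermediate
9 | tert-butyl{[(2S,4R)-7,8-dimethoxy-2-phenylchroman-4-yl]oxy}dimethylsilane | CC(C)(C)[Si](C)(C)O[C@@H]1C[C@@H](c2ccccc2)Oc2c1ccc(OC)c2OC | intermediate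
10 | {[(2S,4R)-6-bromo-7,8-dimethoxy-2-phenylchroman-4-yl]oxy}(tert-butyl)dimethylsilane | CC(C)(C)[Si](C)(C)O[C@@H]1C[C@@H](c2ccccc2)Oc2c1cc(Br)c(OC)c2OC | intermediate
11 | 3-(trimethylsilyl)prop-2-ynal | C[Si](C)(C)C#CC=O | starting material
12 | 6-lithio derivative of 9 (aryllithium) | CC(C)(C)[Si](C)(C)O[C@@H]1C[C@@H](c2ccccc2)Oc2c1cc([Li])c(OC)c2OC | intermediate
13 | 1-Ar-3-(trimethylsilyl)prop-2-yn-1-ol (carbinol epimers) | C[Si](C)(C)C#CC(O)c1cc2c(c(OC)c1OC)O[C@H](c1ccccc1)C[C@H]2O[Si](C)(C)C(C)(C)C | intermediate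
14 | (3-Ar-3-methoxyprop-1-yn-1-yl)trimethylsilane | C[Si](C)(C)C#CC(OC)c1cc2c(c(OC)c1OC)O[C@H](c1ccccc1)C[C@H]2O[Si](C)(C)C(C)(C)C | intermediate
15 | 3-Ar-3-methoxyprop-1-yne | C#CC(OC)c1cc2c(c(OC)c1OC)O[C@H](c1ccccc1)C[C@H]2O[Si](C)(C)C(C)(C)C | intermediate
16 | 3-ArI-3-methoxyprop-1-yne | C#CC(OC)c1c(I)c2c(c(OC)c1OC)O[C@H](c1ccccc1)C[C@H]2O[Si](C)(C)C(C)(C)C | intermediate
17 | lithium acetylide of 16 | [Li]C#CC(OC)c1c(I)c2c(c(OC)c1OC)O[C@H](c1ccccc1)C[C@H]2O[Si](C)(C)C(C)(C)C | intermediate
18 | 4-ArI-4-methoxybut-2-ynal | O=CC#CC(OC)c1c(I)c2c(c(OC)c1OC)O[C@H](c1ccccc1)C[C@H]2O[Si](C)(C)C(C)(C)C | intermediate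
19 | 4-ArI-3,4-dimethoxybut-2-enal (E/Z mixture) | O=CC=C(OC)C(OC)c1c(I)c2c(c(OC)c1OC)O[C@H](c1ccccc1)C[C@H]2O[Si](C)(C)C(C)(C)C | intermediate
20 | methyl 5-oxo-5-phenylpentanoate | COC(=O)CCCC(=O)c1ccccc1 | starting material
21 | methyl (5S)-5-hydroxy-5-phenylpentanoate | COC(=O)CCC[C@H](O)c1ccccc1 | intermediate
22 | (6S)-6-phenyltetrahydro-2H-pyran-2-one | O=C1CCC[C@@H](c2ccccc2)O1 | intermediate
23 | lithium enolate of 22 | [Li]OC1=CCC[C@@H](c2ccccc2)O1 | intermediate
24 | (6S)-3-(4-ArI-1-hydroxy-3,4-dimethoxybut-2-en-1-yl)-6-phenyltetrahydro-2H-pyran-2-one | O=C1O[C@H](c2ccccc2)CCC1C(O)C=C(OC)C(OC)c1c(I)c2c(c(OC)c1OC)O[C@H](c1ccccc1)C[C@H]2O[Si](C)(C)C(C)(C)C | intermediate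
25 | (6S)-3-(4-ArI-3,4-dimethoxybut-2-enoyl)-6-phenyltetrahydro-2H-pyran-2-one | O=C1O[C@H](c2ccccc2)CCC1C(=O)C=C(OC)C(OC)c1c(I)c2c(c(OC)c1OC)O[C@H](c1ccccc1)C[C@H]2O[Si](C)(C)C(C)(C)C | intermediate
26 | (6S)-3-[4-ArI-3,4-dimethoxy-1-(triisopropylsilyloxy)but-2-en-1-ylidene]-6-phenyltetrahydro-2H-pyran-2-one | O=C1O[C@H](c2ccccc2)CCC1=C(O[Si](C(C)C)(C(C)C)C(C)C)C=C(OC)C(OC)c1c(I)c2c(c(OC)c1OC)O[C@H](c1ccccc1)C[C@H]2O[Si](C)(C)C(C)(C)C | intermediate
27 | potassium trienolate of 26 (deprotonated at C-8', charge delocalised to the lactone oxygen) | [K+].[O-]C1=C(CC[C@@H](c2ccccc2)O1)C(O[Si](C(C)C)(C(C)C)C(C)C)=CC(OC)=C(OC)c1c(I)c2c(c(OC)c1OC)O[C@H](c1ccccc1)C[C@H]2O[Si](C)(C)C(C)(C)C | intermediate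
28 | potassium lactolate (C-8'–C-8a' bond formed, O− on C-8a' syn to the iodoaryl group; spatial arrangement at C-8' and C-8a' as in 29) | [K+].COC1=CC(O[Si](C(C)C)(C(C)C)C(C)C)=C2CC[C@@H](c3ccccc3)O[C@@]2([O-])[C@]1(OC)c1c(I)c2c(c(OC)c1OC)O[C@H](c1ccccc1)C[C@H]2O[Si](C)(C)C(C)(C)C | intermediate
29 | (2S,4R,2'S,8'S,8a'S)-pentacyclic ketal: 30 with the C-5' ketone and C-4a'=C-4' alkene replaced by a C-5'(OSi-i-Pr3)=C-4a' silyl dienol ether and C-4' as CH2 | COC1=CC(O[Si](C(C)C)(C(C)C)C(C)C)=C2CC[C@@H](c3ccccc3)O[C@]23Oc2c4c(c(OC)c(OC)c2[C@]13OC)O[C@H](c1ccccc1)C[C@H]4O[Si](C)(C)C(C)(C)C | intermediate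
30 | 4-O-tert-butyldimethylsilyl-6''-demethoxyneocalycopterone (2S,4R,2'S,8'S,8a'S) | COC1=CC(=O)C2=CC[C@@H](c3ccccc3)O[C@]23Oc2c4c(c(OC)c(OC)c2[C@]13OC)O[C@H](c1ccccc1)C[C@H]4O[Si](C)(C)C(C)(C)C | intermediate
31 | 6''-demethoxyneocalycopterone (2S,4R,2'S,8'S,8a'S) | COC1=CC(=O)C2=CC[C@@H](c3ccccc3)O[C@]23Oc2c4c(c(OC)c(OC)c2[C@]13OC)O[C@H](c1ccccc1)C[C@H]4O | target

**Step count and risks**

Total step count: 19. Longest linear sequence: 18 steps (steps 1–12, then 14–19, from compound 1); step 13 is a one-step branch.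

Steps most likely to fail:

1. Step 17 (Proposed new method). The lactolate may collapse by opening of the pyran ring and then undergo vinylogous substitution at C-5' or silyl transfer, copper may arylate a carbon of the trienolate, or the facial selectivity of ring closure relative to C-2' may be poor, all before O-arylation takes place. Fallback, setting out from 26 and returning at 29: the trienolate is generated with KN(SiMe3)2 at −78 °C and trapped on oxygen with Me3SiCl to give the silyl ketene acetal triene F1. Heating in toluene at 100 °C should effect a neutral disrotatory 6π-electrocyclisation (hexatriene to cyclohexadiene) to the mixed silyl ketal F2, in which no alkoxide is ever present; the epimer with the aryl group syn to the silyloxy group is carried on. Selective cleavage of the ketal trimethylsilyl ether with HF·pyridine buffered by excess pyridine at −40 °C gives the free lactol F3. Palladium-catalysed intramolecular aryl etherification of this tertiary alcohol (Pd(OAc)2, 2-(di-tert-butylphosphino)-1,1'-binaphthyl, Cs2CO3, toluene, 70 °C; Buchwald–Hartwig-type C–O coupling) then closes the dihydrofuran ring to 29.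

2. Step 18. The palladium enolate at C-4a' may expel the β-aryloxide (opening the dihydrofuran ketal) faster than it undergoes β-hydride elimination, or palladation may occur at C-6'. Fallback, setting out from 29 and returning at 30: direct selenenylation of the silyl dienol ether with PhSeCl in CH2Cl2 at −78 °C, which involves no metal enolate, gives the α-phenylselanyl ketone F4. Oxidation with H2O2/pyridine at 0 °C and selenoxide syn-elimination, for which only C-4' offers β-hydrogens, gives 30.

3. Step 10. Acid may ionise the electron-rich benzylic silyl and methyl ethers, and substitution at the crowded C-5 may be slow. Fallback, setting out from 13 and returning at 16: acid-free bromination with NBS in MeCN at 0 °C, before the methyl ether is in place, gives the aryl bromide F5. Methylation (NaH, MeI) gives the methyl ether F6, and an aromatic Finkelstein reaction (CuI 10 mol%, NaI, trans-N,N'-dimethylcyclohexane-1,2-diamine, dioxane, 110 °C), run with the alkyne still silylated, gives the aryl iodide F7. Protodesilylation (K2CO3, MeOH) gives 16.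

Further compounds
F1 | step 17 | trimethylsilyl ketene acetal triene from O-silylation of trienolate 27 | C[Si](C)(C)OC1=C(CC[C@@H](c2ccccc2)O1)C(O[Si](C(C)C)(C(C)C)C(C)C)=CC(OC)=C(OC)c1c(I)c2c(c(OC)c1OC)O[C@H](c1ccccc1)C[C@H]2O[Si](C)(C)C(C)(C)C
F2 | step 17 | mixed silyl ketal (trimethylsilyl ether of lactol F3) | COC1=CC(O[Si](C(C)C)(C(C)C)C(C)C)=C2CC[C@@H](c3ccccc3)O[C@@]2(O[Si](C)(C)C)[C@]1(OC)c1c(I)c2c(c(OC)c1OC)O[C@H](c1ccccc1)C[C@H]2O[Si](C)(C)C(C)(C)C
F3 | step 17 | free lactol (hemiketal OH on C-8a', iodoaryl on C-8') | COC1=CC(O[Si](C(C)C)(C(C)C)C(C)C)=C2CC[C@@H](c3ccccc3)O[C@@]2(O)[C@]1(OC)c1c(I)c2c(c(OC)c1OC)O[C@H](c1ccccc1)C[C@H]2O[Si](C)(C)C(C)(C)C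
F4 | step 18 | 4a'-phenylselanyl-4',4a'-dihydro derivative of 30 (C-4a' epimers) | COC1=CC(=O)C2([Se]c3ccccc3)CC[C@@H](c3ccccc3)O[C@]23Oc2c4c(c(OC)c(OC)c2[C@]13OC)O[C@H](c1ccccc1)C[C@H]4O[Si](C)(C)C(C)(C)C
F5 | step 10 | 5-bromo derivative of 13 | C[Si](C)(C)C#CC(O)c1c(Br)c2c(c(OC)c1OC)O[C@H](c1ccccc1)C[C@H]2O[Si](C)(C)C(C)(C)C
F6 | step 10 | 5-bromo derivative of 14 | C[Si](C)(C)C#CC(OC)c1c(Br)c2c(c(OC)c1OC)O[C@H](c1ccccc1)C[C@H]2O[Si](C)(C)C(C)(C)C
F7 | step 10 | 5-iodo derivative of 14 | C[Si](C)(C)C#CC(OC)c1c(I)c2c(c(OC)c1OC)O[C@H](c1ccccc1)C[C@H]2O[Si](C)(C)C(C)(C)C
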